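The data come from a simulation from invented constants; scatter was added.

| setting | green | grey | theta | zeta | alpha |
|---|---|---|---|---|---|
| substrate | 0.056 M | 0.056 M | 0.056 M | 0.056 M | 0.056 M |
| partner | 0.36 equiv | 1.2 equiv | 0.250 equiv | 0.500 equiv | 1.00 equiv |
| remark | run made earlier | run made earlier |  |  |  |
| time |  |  | 12 h | 12 h | 12 h |

| run | time / h | mono adduct / % | substrate / % |
|---|---|---|---|
| green | 1.50 | 17.0 | 70.0 |
| green | 4.00 | 16.6 | 70.2 |
| green | 8.00 | 16.9 | 69.9 |
| green | 12.0 | 16.7 | 70.4 |
| grey | 1.50 | 37.9 | 21.6 |
| grey | 4.00 | 38.3 | 21.8 |
| grey | 8.00 | 37.6 | 21.2 |
| grey | 12.0 | 38.1 | 21.8 |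

(scatter of a reading: 0.3 percentage points)

1. amount of mono adduct at the end, in percent of the substrate charged for theta, zeta, alpha, in this order
2. how that number moves from the first to the last of them (falls, then rises / rises, then falls / rises all the way / falls all the way / hardly changes)

- steps that have been proposed: substrate + partner -> other mono adduct; substrate + partner -> mono adduct; partner + other mono adduct -> bis adduct; partner + mono adduct -> over-reaction product; partner + mono adduct -> bis adduct; partner -> decomposed reagent
- "hardly changes" means that all values lie within two and a half points (for a concentration: within two and a half percent of the largest)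

Begin at the late end of both earlier runs. From 1.50 h to 12.0 h the mono adduct moves about as far as the scatter of 0.3 percentage points allows, so read each run as a step response long past its time constant and freeze it. The means are 16.8% in green and 38.0% in grey. Leave the next run at 12 h, then, and decide how much partner to charge.

Divide each plateau by the equivalents charged and call the result g. It falls from 0.467 in green to 0.316 in grey, which is 0.179 for each equivalent added. Call this the fall-off, the drop of g per added equivalent of partner at 0.056 M substrate. Two runs allow a straight line and nothing finer, so take g as 0.531 minus the fall-off times the equivalents, and multiply by the equivalents to get the plateau. This gives 12.2% for theta, 22.1% for zeta and 35.2% for alpha, so the amount rises from each charge to the next. Charge alpha for the most mono adduct, but expect 1.59 times zeta's amount from twice the partner.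

The forecast stands a little higher than this reckoning at each charge, with 12.4%, 22.3% and 35.8%, gives the shape as rises all the way, and says “the yield rises throughout”.

The flask gives 12.3% for theta, 22.2% for zeta and 35.4% for alpha; the shape is: rises all the way.

    substrate + partner → other mono adduct (k = 0.0387 M⁻¹ s⁻¹)
    substrate + partner → mono adduct (k = 0.0557 M⁻¹ s⁻¹)
    partner + other mono adduct → bis adduct (k = 0.112 M⁻¹ s⁻¹)
    partner + mono adduct → over-reaction product (k = 0.00726 M⁻¹ s⁻¹)
    partner + mono adduct → bis adduct (k = 0.0124 M⁻¹ s⁻¹)
    partner → decomposed reagent (k = 4.66 × 10⁻⁴ s⁻¹)

Alpha's mono adduct is the same at 120 h as at 12.0 h, with the partner, the limiting reagent, at 0% of its charge. Now start from zeta's result, g = 0.444, and apply the fall-off. For alpha it gives 0.355, and alpha's result gives 0.354. For theta it gives 0.489, and theta's result gives 0.492.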